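## Retrosynthetic overview

1. Feature: in each half the C5 methyl on the benzene ring is peri to C4 of the pyran ring. The C4 methyl avoids this contact by standing pseudoaxial, roughly perpendicular to the arene, and so covers one face of the neighbouring C3 (likewise C5′/C4′/C3′).
2. Endgame: the quinone methide comes from C1–H/O–H dehydrogenation of one pyran ring of the C2-symmetric tetraphenol. The phenols come from four aryl methyl ethers.
3. Key disconnection: C3–CH3 and C3′–CH3 are made together by AlMe3 on the methylene-bridged bis(C3 lactol acetate), with methyl entering anti to the C4/C4′ methyls.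
4. C4/C4′ come from Ru–BINAP hydrogenation of a bis(2-arylacrylic acid), whose C4a–C4 bond is made by para C–H borylation and Suzuki coupling. C5–CH3 is installed by bromination/methylation before ring closure, and the C7–CH2–C7′ bridge is made first.
5. Ring order: both benzene rings are bought. Both pyran rings close together as δ-lactones (C8a–C1 and C1–O2, step 9), and no ring is formed afterwards.

Key step: step 11

Assumption: the quinone methide half is a tautomeric pair (6-hydroxy-8-oxo / 8-hydroxy-6-oxo) and is written as the tautomer of the target SMILES; in each twofold step the half-converted species is understood and not numbered.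

## Route

Step 1
Reactants: 1 1,3-dimethoxybenzene; 2 2,6-dimethoxybenzaldehyde
Product: 4 bis(2,6-dimethoxyphenyl)methanol, via 2,6-dimethoxyphenyllithium 3 (not isolated)
Conditions: n-BuLi, THF, 0 °C → rt; then 2, −78 °C → rt; H2O
Reagents that add atoms: none
Why: Directed ortho-lithiation, in which both methoxy groups steer n-BuLi to C2 of 1, followed by 1,2-addition of the aryllithium to the aldehyde, should form the future C7–C–C7′ link with the oxygen pattern already symmetric.

Step 2
Reactants: 4 bis(2,6-dimethoxyphenyl)methanol
Product: 5 bis(2,6-dimethoxyphenyl)methane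
Conditions: Et3SiH, TFA, CH2Cl2, 0 °C
Reagents that add atoms: none
Why: Ionic hydrogenation, since the doubly benzylic alcohol ionises readily to a cation stabilised by four ortho-methoxy groups, which the silane reduces irreversibly.

Step 3
Reactants: 5 bis(2,6-dimethoxyphenyl)methane
Product: 6 bis[2,6-dimethoxy-4-(4,4,5,5-tetramethyl-1,3,2-dioxaborolan-2-yl)phenyl]methane
Conditions: [Ir(OMe)(cod)]2 (cat.), dtbpy (cat.), B2pin2, THF, 80 °C
Reagents that add atoms: bis(pinacolato)diboron, CC1(C)OB(OC1(C)C)B1OC(C)(C)C(C)(C)O1
Why: Sterically governed Ir-catalysed C–H borylation (Hartwig–Miyaura type), because in each 1,2,3-trisubstituted ring only the C–H para to the bridge has no ortho substituent, so boron should go to the future C4a/C4a′.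

Step 4
Reactants: 6 bis(boronate); 7 methyl 2-bromoacrylate
Product: 8 dimethyl 2,2′-[methylenebis(3,5-dimethoxy-4,1-phenylene)]diacrylate
Conditions: 7 (excess), Pd(dppf)Cl2 (cat.), K2CO3, BHT (cat.), THF/H2O, 60 °C
Reagents that add atoms: methyl 2-bromoacrylate 7, C=C(Br)C(=O)OC
Why: Twofold Suzuki–Miyaura coupling of an aryl pinacol boronate with an electron-poor, fast-inserting α-bromoacrylate, in which the mild base, moderate temperature and radical inhibitor should keep the acrylate from polymerising.

Step 5
Reactants: 8 bis(acrylate)
Product: 9 2,2′-[methylenebis(3,5-dimethoxy-4,1-phenylene)]diacrylic acid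
Conditions: LiOH, THF/H2O, rt; then 1 M HCl
Reagents that add atoms: lithium hydroxide, [Li+].[OH-]
Why: Ester saponification in a methanol-free medium, which avoids conjugate addition of alkoxide to the 2-arylacrylate and frees the carboxylic acid that the hydrogenation catalyst needs as a binding group.

Step 6
Reactants: 9 bis(acrylic acid)
Product: 10 (2S,2′S)-2,2′-[methylenebis(3,5-dimethoxy-4,1-phenylene)]dipropanoic acid
Conditions: Ru(OAc)2[(S)-BINAP] (cat.), H2 (100 atm), MeOH, rt
Reagents that add atoms: none
Why: Noyori asymmetric hydrogenation of 2-arylacrylic acids, in which carboxylate binding to Ru fixes the olefin face and the (S)-ligand should give the (S)-acid as in the profen series, so setting C4 and C4′, while the twofold reaction diverts most mismatched events into the meso isomer (Horeau amplification), to be removed by crystallisation at 14.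

Step 7
Reactants: 10 bis(propanoic acid)
Product: 11 (2S,2′S)-2,2′-[methylenebis(2-bromo-3,5-dimethoxy-4,1-phenylene)]dipropanoic acid
Conditions: NBS (2 equiv), MeCN, −10 → 0 °C, dark
Reagents that add atoms: N-bromosuccinimide, O=C1CCC(=O)N1Br
Why: Electrophilic aromatic bromination, in which the two free positions of each ring are equivalent (ortho to one OMe, para to the other) and the first bromine deactivates its ring and twists the adjacent OMe out of conjugation, so two equivalents should stop at one bromine (C5, C5′) per ring.

Step 8
Reactants: 11 bis(bromo acid)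
Product: 12 (2S,2′S)-2,2′-[methylenebis(3,5-dimethoxy-2-methyl-4,1-phenylene)]dipropanoic acid
Conditions: MeB(OH)2, Pd(OAc)2/SPhos (cat.), K3PO4, toluene/H2O, 100 °C; then 1 M HCl
Reagents that add atoms: methylboronic acid, CB(O)O
Why: Suzuki–Miyaura methylation with a bulky biarylphosphine suited to a di-ortho-substituted bromide, run on the carboxylate salt, whose α-C–H phosphate cannot remove, so C4 should keep its configuration, which would be less certain for a lactone under the same base.

Step 9
Reactants: 12 bis(methylated acid)
Product: 14 7,7′-methylenebis[(4S)-6,8-dimethoxy-4,5-dimethylisochroman-3-one], via bis(hydroxymethyl) diacid 13 (not isolated)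
Conditions: aq CH2O (37%), conc. HCl, AcOH, 50 °C
Reagents that add atoms: formaldehyde, C=O
Why: Acid-mediated hydroxymethylation/lactonisation (the classical isochroman-3-one synthesis from arylacetic acids), which can only strike C8a, the sole free position and ortho/para to the two OMe groups, so no second formaldehyde can enter, and the C5 methyl already present holds C4–H near the ring plane, which disfavours enolisation of the lactone.

Step 10
Reactants: 14 bis(lactone)
Product: 16 7,7′-methylenebis[(4S)-3-acetoxy-6,8-dimethoxy-4,5-dimethylisochroman] (anomer mixture; drawn as the 3R trans anomer), via bis(diisobutylaluminium hemiacetal) 15 (not isolated)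
Conditions: DIBAL-H, CH2Cl2, −78 °C; then pyridine, DMAP, Ac2O, −78 → −20 °C
Reagents that add atoms: acetic anhydride, CC(=O)OC(C)=O
Why: Reductive acetylation of a lactone to an α-acetoxy ether, in which the tetrahedral aluminium hemiacetal persists at −78 °C and is acetylated in situ, so the free lactol/hydroxy-aldehyde with its epimerisable C4–H is never released.

Step 11
Reactants: 16 bis(lactol acetate); 17 trimethylaluminium
Product: 18 7,7′-methylenebis[(3R,4S)-6,8-dimethoxy-3,4,5-trimethylisochroman]
Conditions: AlMe3 (excess), CH2Cl2/hexane, −78 → 0 °C; aqueous work-up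
Reagents that add atoms: trimethylaluminium 17, C[Al](C)C
Why: AlMe3 binds the acetate, the C3–OAc bond ionises with help from the O2 lone pair, and the acetoxy-aluminate partner passes a methyl group to C3 within the ion pair, the same sequence running independently at C3′. This is the known Lewis-acid substitution of six-membered lactol acetates (α-acetoxy ethers) by organoaluminium reagents through oxocarbenium ions. No ring is closed, since both pyran rings are in place and only the C3–CH3 and C3′–CH3 bonds are formed. Because O2=C3 and the arene bond C4a=C8a lie 1,4 to each other, the cation is a flattened boat of the 1,4-dihydronaphthalene type rather than a half-chair; the peri C5 methyl pushes the C4 methyl into the pseudoaxial bow position over one face of C3, so methyl should arrive from the open convex face and give the trans (3R,4S) pair, each new centre being controlled by the C4 centre of its own half. The step needs facial selectivity at both sites and chemoselectivity against proton loss from C4 and scission of C1–O2: the C4–H bond lies near the nodal plane of the cationic π system and the derived isochromene would force the C4 and C5 methyls into one plane, which should slow elimination, while the mild Lewis acid, low temperature and in-cage methyl transfer are meant to outrun cleavage at the 2,4-dimethoxybenzyl-type C1. The anomeric composition of 16 does not matter because C3 becomes planar.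

Step 12
Reactants: 18 bis(isochroman) tetramethyl ether
Product: 19 7,7′-methylenebis[(3R,4S)-3,4,5-trimethylisochroman-6,8-diol]
Conditions: EtSNa (excess), DMF, 140 °C, Ar; then 1 M HCl to pH 5
Reagents that add atoms: none
Why: SN2 O-demethylation of aryl methyl ethers by thiolate, helped by all four OMe groups being flanked by two ortho substituents and twisted out of conjugation, in a basic medium free of Lewis acid that should spare the acid-labile C1–O2 bonds, the methylene bridge and the non-acidic C3/C4 centres.

Step 13
Reactants: 19 tetraphenol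
Product: 20 dicitrinone I
Conditions: DDQ (≤1 equiv, slow addition), 1,4-dioxane, rt
Reagents that add atoms: none
Why: DDQ dehydrogenation, in which hydride abstraction from C1–H (α to O2 and ortho/para to the two phenolic OH groups) gives an oxocarbenium ion that loses a phenolic proton to the push–pull quinone methide, as known for isochromans and p-hydroxybenzyl ethers, while limiting the oxidant should favour reaction of one half only, leave C3/C4 untouched and allow unreacted 19 to be recycled.

## Compound list

1 | 1,3-dimethoxybenzene | COc1cccc(OC)c1 | starting material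
2 | 2,6-dimethoxybenzaldehyde | COc1cccc(OC)c1C=O | starting material
3 | 2,6-dimethoxyphenyllithium | [Li]c1c(OC)cccc1OC | intermediate
4 | bis(2,6-dimethoxyphenyl)methanol | OC(c1c(OC)cccc1OC)c1c(OC)cccc1OC | intermediate
5 | bis(2,6-dimethoxyphenyl)methane | C(c1c(OC)cccc1OC)c1c(OC)cccc1OC | intermediate
6 | bis[2,6-dimethoxy-4-(pinacolatoboryl)phenyl]methane | C(c1c(OC)cc(B2OC(C)(C)C(C)(C)O2)cc1OC)c1c(OC)cc(B2OC(C)(C)C(C)(C)O2)cc1OC | intermediate
7 | methyl 2-bromoacrylate | C=C(Br)C(=O)OC | starting material
8 | dimethyl 2,2′-[methylenebis(3,5-dimethoxy-4,1-phenylene)]diacrylate | C(c1c(OC)cc(C(=C)C(=O)OC)cc1OC)c1c(OC)cc(C(=C)C(=O)OC)cc1OC | intermediate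
9 | 2,2′-[methylenebis(3,5-dimethoxy-4,1-phenylene)]diacrylic acid | C(c1c(OC)cc(C(=C)C(=O)O)cc1OC)c1c(OC)cc(C(=C)C(=O)O)cc1OC | intermediate
10 | (2S,2′S)-2,2′-[methylenebis(3,5-dimethoxy-4,1-phenylene)]dipropanoic acid | C(c1c(OC)cc([C@H](C)C(=O)O)cc1OC)c1c(OC)cc([C@H](C)C(=O)O)cc1OC | intermediate
11 | (2S,2′S)-2,2′-[methylenebis(2-bromo-3,5-dimethoxy-4,1-phenylene)]dipropanoic acid | C(c1c(OC)c(Br)c([C@H](C)C(=O)O)cc1OC)c1c(OC)c(Br)c([C@H](C)C(=O)O)cc1OC | intermediate
12 | (2S,2′S)-2,2′-[methylenebis(3,5-dimethoxy-2-methyl-4,1-phenylene)]dipropanoic acid | C(c1c(OC)c(C)c([C@H](C)C(=O)O)cc1OC)c1c(OC)c(C)c([C@H](C)C(=O)O)cc1OC | intermediate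
13 | (2S,2′S)-2,2′-{methylenebis[2-(hydroxymethyl)-3,5-dimethoxy-6-methyl-4,1-phenylene]}dipropanoic acid | C(c1c(OC)c(C)c([C@H](C)C(=O)O)c(CO)c1OC)c1c(OC)c(C)c([C@H](C)C(=O)O)c(CO)c1OC | intermediate
14 | 7,7′-methylenebis[(4S)-6,8-dimethoxy-4,5-dimethylisochroman-3-one] | C(c1c(OC)c(C)c2c(c1OC)COC(=O)[C@H]2C)c1c(OC)c(C)c2c(c1OC)COC(=O)[C@H]2C | intermediate
15 | bis(diisobutylaluminium hemiacetal) of 14 (C3/C3′ undefined) | C(c1c(OC)c(C)c2c(c1OC)COC(O[Al](CC(C)C)CC(C)C)[C@H]2C)c1c(OC)c(C)c2c(c1OC)COC(O[Al](CC(C)C)CC(C)C)[C@H]2C | intermediate
16 | 7,7′-methylenebis[(4S)-3-acetoxy-6,8-dimethoxy-4,5-dimethylisochroman], anomer mixture, drawn as the (3R,4S) trans anomer | C(c1c(OC)c(C)c2c(c1OC)CO[C@H](OC(C)=O)[C@H]2C)c1c(OC)c(C)c2c(c1OC)CO[C@H](OC(C)=O)[C@H]2C | intermediate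
17 | trimethylaluminium | C[Al](C)C | starting material
18 | 7,7′-methylenebis[(3R,4S)-6,8-dimethoxy-3,4,5-trimethylisochroman] | C(c1c(OC)c(C)c2c(c1OC)CO[C@H](C)[C@H]2C)c1c(OC)c(C)c2c(c1OC)CO[C@H](C)[C@H]2C | intermediate
19 | 7,7′-methylenebis[(3R,4S)-3,4,5-trimethylisochroman-6,8-diol] | C(c1c(O)c(C)c2c(c1O)CO[C@H](C)[C@H]2C)c1c(O)c(C)c2c(c1O)CO[C@H](C)[C@H]2C | intermediate
20 | dicitrinone I | CC1=C2C(=CO[C@H](C)[C@H]2C)C(=O)C(Cc2c(O)c(C)c3c(c2O)CO[C@H](C)[C@H]3C)=C1O | target

## Step count

Total step count: 13.
Longest linear sequence: 13 steps (1 or 2 → 20).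

## Steps most likely to fail

**Step 11 (twofold methyl transfer).**
- Facial selectivity may be incomplete at one of the two sites.
- The oxocarbenium ion may fragment at the electron-rich benzylic C1–O2 bond.
- A proton may be lost from C4.
- Methyl may be transferred to the acetate carbonyl instead of C3.

The fallback sets out from diacid 12 and returns at 18. It makes the C3 centre by hydride addition to an open chain and closes the rings last. Excess methyllithium (Et2O, 0 °C) converts both carboxylic acids into the bis(methyl ketone) F1. L-Selectride (THF, −78 °C) reduces each ketone under Felkin–Anh control. With aryl as the large group and hydride as the nucleophile this gives the threo alcohol, whereas methyl addition to the open aldehyde would give the erythro isomer, so the product is the (2R,3S,2′R,3′S)-diol F2. An oxa-Pictet–Spengler reaction with dimethoxymethane and BF3·OEt2 (CH2Cl2, 0 °C) then closes both pyran rings at the only free positions C8a/C8a′ and gives 18.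

**Step 13 (mono-dehydrogenation).**
- The second half may be oxidised statistically.
- The free bisphenol unit may be oxidised instead, either by phenolic coupling across the bridge to a spirodienone or by hydride loss from the bridge methylene.

The fallback sets out from 18 and returns at 20, with oxidation placed before deprotection. DDQ (1 equiv, CH2Cl2/MeOH, rt) oxidises one C1–H of the tetramethyl ether, which carries no free phenol, to the mono(1-methoxy acetal) F3. This should be separable from 18 and from the bis-acetal by polarity. BBr3 (CH2Cl2, −78 → 0 °C, then aq NaHCO3) removes the four aryl methyl groups and ionises the acetal, and the oxidised half collapses to the quinone methide. The other half, if its C1–O2 bond was opened, should reclose through its hydroxybenzyl cation. Both arenes are hexasubstituted, so this cation has no Friedel–Crafts outlet.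

**Step 12 (fourfold demethylation).**
- Conversion may be incomplete, because the second methyl on each ring must leave from a phenoxide.
- A phenoxide may drive opening of the C1–O2 bond, followed by capture of the quinone methide by thiolate.

The fallback sets out from bis(lactone) 14 and returns at 19. It exchanges the spectator groups before the key step so that the last deprotection is mild.
- BBr3 (CH2Cl2, −78 → 0 °C) gives the tetraphenol bis(lactone) F4. Any cleaved C1–O bond is re-formed by the neighbouring carboxylic acid on work-up.
- TBSCl/imidazole (DMF, rt) is a weakly basic silylation that should not trigger quinone methide formation or C4 epimerisation. It gives the tetrakis(TBS ether) bis(lactone) F5.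
- DIBAL-H, then pyridine/DMAP/Ac2O, gives the silylated bis(lactol acetate) F6.
- AlMe3 (CH2Cl2, −78 → 0 °C) gives the silylated bis(isochroman) F7 under the same peri control.
- TBAF buffered with AcOH (THF, 0 °C) releases 19.

## Further compounds

F1 | step 11 | (3S,3′S)-3,3′-[methylenebis(3,5-dimethoxy-2-methyl-4,1-phenylene)]dibutan-2-one | C(c1c(OC)c(C)c([C@H](C)C(C)=O)cc1OC)c1c(OC)c(C)c([C@H](C)C(C)=O)cc1OC
F2 | step 11 | (2R,3S,2′R,3′S)-3,3′-[methylenebis(3,5-dimethoxy-2-methyl-4,1-phenylene)]dibutan-2-ol | C(c1c(OC)c(C)c([C@H](C)[C@@H](C)O)cc1OC)c1c(OC)c(C)c([C@H](C)[C@@H](C)O)cc1OC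
F3 | step 13 | mono(1-methoxy acetal) of 18 (C1 undefined) | C(c1c(OC)c(C)c2c(c1OC)C(OC)O[C@H](C)[C@H]2C)c1c(OC)c(C)c2c(c1OC)CO[C@H](C)[C@H]2C
F4 | step 12 | 7,7′-methylenebis[(4S)-6,8-dihydroxy-4,5-dimethylisochroman-3-one] | C(c1c(O)c(C)c2c(c1O)COC(=O)[C@H]2C)c1c(O)c(C)c2c(c1O)COC(=O)[C@H]2C
F5 | step 12 | 7,7′-methylenebis[(4S)-6,8-bis(tert-butyldimethylsilyloxy)-4,5-dimethylisochroman-3-one] | C(c1c(O[Si](C)(C)C(C)(C)C)c(C)c2c(c1O[Si](C)(C)C(C)(C)C)COC(=O)[C@H]2C)c1c(O[Si](C)(C)C(C)(C)C)c(C)c2c(c1O[Si](C)(C)C(C)(C)C)COC(=O)[C@H]2C
F6 | step 12 | 7,7′-methylenebis[(4S)-3-acetoxy-6,8-bis(tert-butyldimethylsilyloxy)-4,5-dimethylisochroman] (anomer mixture) | C(c1c(O[Si](C)(C)C(C)(C)C)c(C)c2c(c1O[Si](C)(C)C(C)(C)C)COC(OC(C)=O)[C@H]2C)c1c(O[Si](C)(C)C(C)(C)C)c(C)c2c(c1O[Si](C)(C)C(C)(C)C)COC(OC(C)=O)[C@H]2C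
F7 | step 12 | 7,7′-methylenebis[(3R,4S)-6,8-bis(tert-butyldimethylsilyloxy)-3,4,5-trimethylisochroman] | C(c1c(O[Si](C)(C)C(C)(C)C)c(C)c2c(c1O[Si](C)(C)C(C)(C)C)CO[C@H](C)[C@H]2C)c1c(O[Si](C)(C)C(C)(C)C)c(C)c2c(c1O[Si](C)(C)C(C)(C)C)CO[C@H](C)[C@H]2C
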